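**Plan**
Retrosynthesis: once the acetyl and protecting groups are set aside, ring A is removed whole by cutting C4a–C5, C5–C6, C7–C8 and C8–C8a. The biaryl bond C2–C1' between rings C and B is cut next.
Enabling feature: ring A carries its two oxygens meta (C5-OH, C7-OH) and is fused through C4a–C8a to a 4-pyranone (ring C) that holds C3–O and C4=O. A vinylketene/ynol ether benzannulation delivers such a meta pair (ketene C=O → C5-OH, ynol O → C7-O), and kojic acid is ring C with O1, C3–O and C4=O in place.
Forward order: ring B is dressed from vanillin as a boronate and ring C is taken from kojic acid as a bromide. Suzuki coupling joins them, CH2OH is raised to COCHN2, and ring A is closed last onto the one free pyranone C–H.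
Endgame: the MOM group is removed, 5'-OH is acetylated beside the chelated 5-OH, and both benzyl ethers are hydrogenolysed.
Stereochemistry: the target has no stereocentre, no stereogenic double bond and no locked axis, so nothing has to be set. The transient sp3 carbons of the key step vanish on aromatisation.

Key step: step 12

Remark: Ar stands for 2-(benzyloxy)-4-methoxy-5-(methoxymethoxy)phenyl, and flavone numbering (O1 to C8a, ring B primed) is used for the atoms of the key step. The 5'-oxygen travels as a MOM ether because it must pass NBS, zerovalent palladium, a ketene and light. Benzyloxyethyne is assumed to be usable as a cold, freshly made solution.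

Step 1
Reactants: 1 vanillin (4-hydroxy-3-methoxybenzaldehyde)
Product: 2 3-methoxy-4-(methoxymethoxy)benzaldehyde
Conditions: MOMCl, iPr2NEt, CH2Cl2, 0 °C → rt
Reagents that add atoms: chloromethyl methyl ether, COCCl
Why: Williamson-type O-alkylation (MOM protection) of the only acidic OH gives an acetal that withstands base, organolithium, palladium, light and heat and later falls to mild acid without touching benzyl ethers.

Step 2
Reactants: 2 3-methoxy-4-(methoxymethoxy)benzaldehyde
Product: 4 3-methoxy-4-(methoxymethoxy)phenol, via aryl formate 3 (not isolated)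
Conditions: mCPBA, CH2Cl2, rt; aq NaHCO3 wash; crude formate, K2CO3 (cat.), MeOH, rt
Reagents that add atoms: meta-chloroperoxybenzoic acid, OOC(=O)c1cccc(Cl)c1
Why: In this Baeyer–Villiger (Dakin-type) oxidation the electron-rich aryl group, para to an alkoxy donor, migrates in preference to hydride, and the labile formate 3 is methanolysed to the phenol that becomes the 2'-oxygen.

Step 3
Reactants: 4 3-methoxy-4-(methoxymethoxy)phenol
Product: 5 4-(benzyloxy)-2-methoxy-1-(methoxymethoxy)benzene
Conditions: BnBr, K2CO3, DMF, rt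
Reagents that add atoms: benzyl bromide, BrCc1ccccc1
Why: Williamson ether synthesis on the single free phenol installs benzyl, chosen so that 2'-O and 7-O are released together in the last step.

Step 4
Reactants: 5 4-(benzyloxy)-2-methoxy-1-(methoxymethoxy)benzene
Product: 6 1-(benzyloxy)-2-bromo-5-methoxy-4-(methoxymethoxy)benzene
Conditions: NBS, MeCN, 0 °C, dark
Reagents that add atoms: N-bromosuccinimide, O=C1CCC(=O)N1Br
Why: Electrophilic aromatic bromination of a 1,2,4-trialkoxybenzene goes to the one carbon that is para to OMe, ortho to OBn and not flanked by two substituents (the future C1'), while polar dark conditions suppress benzylic radical bromination.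

Step 5
Reactants: 6 1-(benzyloxy)-2-bromo-5-methoxy-4-(methoxymethoxy)benzene
Product: 8 2-[2-(benzyloxy)-4-methoxy-5-(methoxymethoxy)phenyl]-4,4,5,5-tetramethyl-1,3,2-dioxaborolane, via aryllithium 7 (not isolated)
Conditions: n-BuLi, THF, −78 °C; then iPrOBpin, −78 °C → rt
Reagents that add atoms: 2-isopropoxy-4,4,5,5-tetramethyl-1,3,2-dioxaborolane, CC(C)OB1OC(C)(C)C(C)(C)O1
Why: Bromine–lithium exchange at −78 °C is faster than MOM-directed or benzylic metalation, and borylation of aryllithium 7 with the isopropoxy boronate gives a pinacol ester that needs no acidic work-up.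

Step 6
Reactants: 9 kojic acid (5-hydroxy-2-(hydroxymethyl)-4H-pyran-4-one)
Product: 10 2-bromo-3-hydroxy-6-(hydroxymethyl)-4H-pyran-4-one (6-bromokojic acid)
Conditions: NBS, MeCN, rt
Reagents that add atoms: N-bromosuccinimide, O=C1CCC(=O)N1Br
Why: Electrophilic halogenation of the enolic hydroxypyranone proceeds, as with a phenol, at the free carbon ortho to OH and next to the ring oxygen, which is the future flavone C2.

Step 7
Reactants: 10 2-bromo-3-hydroxy-6-(hydroxymethyl)-4H-pyran-4-one
Product: 11 2-bromo-6-(hydroxymethyl)-3-methoxy-4H-pyran-4-one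
Conditions: MeI, K2CO3, DMF, rt
Reagents that add atoms: iodomethane, CI
Why: In this Williamson O-methylation carbonate deprotonates only the acidic enolic OH, so the primary alcohol stays free and the flavone 3-OMe is installed.

Step 8
Reactants: 11 2-bromo-6-(hydroxymethyl)-3-methoxy-4H-pyran-4-one; 8 2-[2-(benzyloxy)-4-methoxy-5-(methoxymethoxy)phenyl]-4,4,5,5-tetramethyl-1,3,2-dioxaborolane
Product: 12 2-[2-(benzyloxy)-4-methoxy-5-(methoxymethoxy)phenyl]-6-(hydroxymethyl)-3-methoxy-4H-pyran-4-one
Conditions: Pd(OAc)2 (5 mol %), SPhos (10 mol %), K3PO4, 1,4-dioxane/H2O, 80 °C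
Reagents that add atoms: none
Why: In this Suzuki–Miyaura coupling the C–Br bond of the 2-bromo-4-pyranone is a vinylogous acyl bromide that adds readily to zerovalent palladium, and the bulky electron-rich biarylphosphine carries the doubly ortho-substituted transmetalation and reductive elimination that form C2–C1'.

Step 9
Reactants: 12 2-Ar-6-(hydroxymethyl)-3-methoxy-4H-pyran-4-one
Product: 14 6-[2-(benzyloxy)-4-methoxy-5-(methoxymethoxy)phenyl]-5-methoxy-4-oxo-4H-pyran-2-carboxylic acid, via pyranone aldehyde 13 (not isolated)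
Conditions: TEMPO (cat.), PhI(OAc)2, MeCN/H2O, rt
Reagents that add atoms: water, O
Why: In this oxoammonium oxidation (TEMPO/PhI(OAc)2 in aqueous medium) aldehyde 13, attached to an electron-poor ring, hydrates readily and is oxidised on to the acid under conditions mild enough for the MOM, benzyl and trialkoxyaryl groups.

Step 10
Reactants: 14 6-Ar-5-methoxy-4-oxo-4H-pyran-2-carboxylic acid
Product: 16 2-[2-(benzyloxy)-4-methoxy-5-(methoxymethoxy)phenyl]-6-(diazoacetyl)-3-methoxy-4H-pyran-4-one, via mixed anhydride 15 (not isolated)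
Conditions: iBuOCOCl, N-methylmorpholine, THF, −20 °C; then CH2N2, Et2O, −20 → 0 °C
Reagents that add atoms: diazomethane, C=[N+]=[N-]
Why: In this Arndt–Eistert-type acylation of diazomethane the acid is activated as carbonic anhydride 15 under buffered, HCl-free conditions that spare the MOM ether, and diazomethane attacks the more electrophilic pyranoyl carbonyl while low temperature and limited excess hold back addition to the ring double bond.

Step 11
Reactants: 17 benzyl alcohol; 18 trichloroethylene
Product: 21 benzyloxyethyne, via dichlorovinyl ether 19 (not isolated), via lithium acetylide 20 (not isolated)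
Conditions: KH, THF, 0 °C; 18, −50 °C → rt; n-BuLi (2.3 equiv), −78 → −40 °C; MeOH, −78 °C; cold pentane extraction
Reagents that add atoms: none
Why: In this one-pot ynol ether synthesis from trichloroethylene the alkoxide gives dichloroenol ether 19, two equivalents of n-BuLi effect loss of HCl and chlorine–lithium exchange to acetylide 20, and cold protonation gives an alkyne that has no β-hydrogen for retro-ene loss but is used at once because benzyl ynol ethers rearrange sigmatropically on heating.

Step 12
Reactants: 16 2-Ar-6-(diazoacetyl)-3-methoxy-4H-pyran-4-one; 21 benzyloxyethyne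
Product: 26 7-(benzyloxy)-2-[2-(benzyloxy)-4-methoxy-5-(methoxymethoxy)phenyl]-5-hydroxy-3-methoxy-4H-chromen-4-one, via pyranonylketene 22 (not isolated), via vinylcyclobutenone 23 (not isolated), via dienylketene 24 (not isolated), via cyclohexadienone 25 (not isolated)
Conditions: 21 (2.5 equiv), degassed ClCH2CH2Cl (0.05 M), hν (405 nm LED), 10–20 °C until N2 evolution ends; then dark, 80 °C
Reagents that add atoms: none
Why: Proposed new method: excitation of the diazo n–π* band expels N2 and the pyranonyl group shifts to the diazo carbon (photo-Wolff rearrangement, bond C8–C8a), so that ketene 22 is conjugated with the C8a=C4a double bond of the pyranone; the nucleophilic terminal carbon of 21 attacks the ketene carbonyl carbon and the [2+2] adduct 23 holds bonds C5–C6 and C7–C8. In the dark at 80 °C 23 opens by reversible conrotatory 4π ring opening to dienylketene 24, whose isomer with the ketene arm cis to the pyranonyl group closes ring A by disrotatory 6π electrocyclisation between the ketene carbon and the pyranone C–H carbon (bond C4a–C5), and dienone 25 then tautomerises irreversibly to the hydrogen-bonded phenol 26. The closest known reaction type is the photochemical Danheiser benzannulation of alkenyl, aryl and heteroaryl diazomethyl ketones with alkoxy-, siloxy- and aminoalkynes; a 4-pyranone has not served as the ene part, but its ring double bond is much less aromatic than the benzene, furan or thiophene bonds that do take part, and the electron-poor ketene should be captured faster by the ynol ether. The step needs regioselectivity only, and the substrate fixes it: ynol ether polarisation ties the OBn-bearing carbon to the former diazo carbon (OBn at C7, next to C8), the ketene oxygen ends as 5-OH meta to it, and the pyranone has a single unsubstituted carbon on which the 6π closure can end. No stereocentre remains, because the sp3 carbons of racemic 23 and 25 become aromatic. Chemoselectivity rests on the 405 nm light, which the MOM, methyl and benzyl ethers do not absorb, on stopping irradiation once N2 evolution ends, and on the chelated 5-OH, which is a poor nucleophile toward residual ketene and lets the 5-hydroxyflavone shed excitation by proton transfer.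

Step 13
Reactants: 26 7-(benzyloxy)-2-Ar-5-hydroxy-3-methoxy-4H-chromen-4-one
Product: 27 7-(benzyloxy)-2-[2-(benzyloxy)-5-hydroxy-4-methoxyphenyl]-5-hydroxy-3-methoxy-4H-chromen-4-one
Conditions: HCl (aq, cat.), MeOH/THF, 45 °C
Reagents that add atoms: none
Why: Acid-catalysed acetal hydrolysis (MOM cleavage) frees 5'-OH, while aryl benzyl and methyl ethers and the flavone core are inert to dilute HCl.

Step 14
Reactants: 27 7-(benzyloxy)-2-[2-(benzyloxy)-5-hydroxy-4-methoxyphenyl]-5-hydroxy-3-methoxy-4H-chromen-4-one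
Product: 28 4-(benzyloxy)-5-[7-(benzyloxy)-5-hydroxy-3-methoxy-4-oxo-4H-chromen-2-yl]-2-methoxyphenyl acetate
Conditions: Ac2O (1.05 equiv), pyridine, CH2Cl2, 0 °C
Reagents that add atoms: acetic anhydride, CC(=O)OC(C)=O
Why: This O-acylation is chemoselective because the 5-OH is locked in a strong hydrogen bond to C4=O and is a poor nucleophile without DMAP or heat, so one equivalent of anhydride goes to the free 5'-phenol.

Step 15
Reactants: 28 4-(benzyloxy)-5-[7-(benzyloxy)-5-hydroxy-3-methoxy-4-oxo-4H-chromen-2-yl]-2-methoxyphenyl acetate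
Product: 29 5,7,2',5'-tetrahydroxy-3,4'-dimethoxyflavone 5'-acetate
Conditions: H2 (1 atm), 10% Pd/C, EtOAc/THF, rt
Reagents that add atoms: none
Why: Catalytic hydrogenolysis removes both aryl benzyl ethers, and in a neutral aprotic solvent the aryl acetate is neither cleaved nor transferred (its ring B oxygen neighbours are an OMe and a para OH) while the tetrasubstituted C2=C3 bond is not reduced at one atmosphere.

**Compound list**
1 | vanillin (4-hydroxy-3-methoxybenzaldehyde) | COc1cc(C=O)ccc1O | starting material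
2 | 3-methoxy-4-(methoxymethoxy)benzaldehyde | COCOc1ccc(C=O)cc1OC | intermediate
3 | 3-methoxy-4-(methoxymethoxy)phenyl formate | COCOc1ccc(OC=O)cc1OC | intermediate
4 | 3-methoxy-4-(methoxymethoxy)phenol | COCOc1ccc(O)cc1OC | intermediate
5 | 4-(benzyloxy)-2-methoxy-1-(methoxymethoxy)benzene | COCOc1ccc(OCc2ccccc2)cc1OC | intermediate
6 | 1-(benzyloxy)-2-bromo-5-methoxy-4-(methoxymethoxy)benzene | COCOc1cc(Br)c(OCc2ccccc2)cc1OC | intermediate
7 | [2-(benzyloxy)-4-methoxy-5-(methoxymethoxy)phenyl]lithium | [Li]c1cc(OCOC)c(OC)cc1OCc1ccccc1 | intermediate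
8 | 2-[2-(benzyloxy)-4-methoxy-5-(methoxymethoxy)phenyl]-4,4,5,5-tetramethyl-1,3,2-dioxaborolane | COCOc1cc(B2OC(C)(C)C(C)(C)O2)c(OCc2ccccc2)cc1OC | intermediate
9 | kojic acid (5-hydroxy-2-(hydroxymethyl)-4H-pyran-4-one) | OCc1cc(=O)c(O)co1 | starting material
10 | 2-bromo-3-hydroxy-6-(hydroxymethyl)-4H-pyran-4-one | OCc1cc(=O)c(O)c(Br)o1 | intermediate
11 | 2-bromo-6-(hydroxymethyl)-3-methoxy-4H-pyran-4-one | OCc1cc(=O)c(OC)c(Br)o1 | intermediate
12 | 2-[2-(benzyloxy)-4-methoxy-5-(methoxymethoxy)phenyl]-6-(hydroxymethyl)-3-methoxy-4H-pyran-4-one | OCc1cc(=O)c(OC)c(-c2cc(OCOC)c(OC)cc2OCc2ccccc2)o1 | intermediate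
13 | 6-[2-(benzyloxy)-4-methoxy-5-(methoxymethoxy)phenyl]-5-methoxy-4-oxo-4H-pyran-2-carbaldehyde | O=Cc1cc(=O)c(OC)c(-c2cc(OCOC)c(OC)cc2OCc2ccccc2)o1 | intermediate
14 | 6-[2-(benzyloxy)-4-methoxy-5-(methoxymethoxy)phenyl]-5-methoxy-4-oxo-4H-pyran-2-carboxylic acid | OC(=O)c1cc(=O)c(OC)c(-c2cc(OCOC)c(OC)cc2OCc2ccccc2)o1 | intermediate
15 | mixed anhydride of 14 with isobutyl hydrogen carbonate | CC(C)COC(=O)OC(=O)c1cc(=O)c(OC)c(-c2cc(OCOC)c(OC)cc2OCc2ccccc2)o1 | intermediate
16 | 2-[2-(benzyloxy)-4-methoxy-5-(methoxymethoxy)phenyl]-6-(diazoacetyl)-3-methoxy-4H-pyran-4-one | [N-]=[N+]=CC(=O)c1cc(=O)c(OC)c(-c2cc(OCOC)c(OC)cc2OCc2ccccc2)o1 | intermediate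
17 | benzyl alcohol | OCc1ccccc1 | starting material
18 | trichloroethylene | ClC=C(Cl)Cl | starting material
19 | benzyl (E)-1,2-dichlorovinyl ether | Cl/C=C(/Cl)OCc1ccccc1 | intermediate
20 | lithium (benzyloxy)acetylide | [Li]C#COCc1ccccc1 | intermediate
21 | benzyloxyethyne | C#COCc1ccccc1 | intermediate
22 | 2-(6-Ar-5-methoxy-4-oxo-4H-pyran-2-yl)ethenone (pyranonylketene) | O=C=Cc1cc(=O)c(OC)c(-c2cc(OCOC)c(OC)cc2OCc2ccccc2)o1 | intermediate
23 | 3-(benzyloxy)-4-(6-Ar-5-methoxy-4-oxo-4H-pyran-2-yl)cyclobut-2-en-1-one (racemic) | O=C1C=C(OCc2ccccc2)C1c1cc(=O)c(OC)c(-c2cc(OCOC)c(OC)cc2OCc2ccccc2)o1 | intermediate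
24 | (3E)-3-(benzyloxy)-4-(6-Ar-5-methoxy-4-oxo-4H-pyran-2-yl)buta-1,3-dien-1-one (ketene arm cis to pyranonyl) | O=C=C/C(OCc1ccccc1)=C\c1cc(=O)c(OC)c(-c2cc(OCOC)c(OC)cc2OCc2ccccc2)o1 | intermediate
25 | 7-(benzyloxy)-2-Ar-3-methoxy-4aH-chromene-4,5-dione (racemic keto tautomer of 26) | O=C1C=C(OCc2ccccc2)C=C2OC(-c3cc(OCOC)c(OC)cc3OCc3ccccc3)=C(OC)C(=O)C12 | intermediate
26 | 7-(benzyloxy)-2-[2-(benzyloxy)-4-methoxy-5-(methoxymethoxy)phenyl]-5-hydroxy-3-methoxy-4H-chromen-4-one | COc1c(-c2cc(OCOC)c(OC)cc2OCc2ccccc2)oc2cc(OCc3ccccc3)cc(O)c2c1=O | intermediate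
27 | 7-(benzyloxy)-2-[2-(benzyloxy)-5-hydroxy-4-methoxyphenyl]-5-hydroxy-3-methoxy-4H-chromen-4-one | COc1c(-c2cc(O)c(OC)cc2OCc2ccccc2)oc2cc(OCc3ccccc3)cc(O)c2c1=O | intermediate
28 | 4-(benzyloxy)-5-[7-(benzyloxy)-5-hydroxy-3-methoxy-4-oxo-4H-chromen-2-yl]-2-methoxyphenyl acetate | COc1c(-c2cc(OC(C)=O)c(OC)cc2OCc2ccccc2)oc2cc(OCc3ccccc3)cc(O)c2c1=O | intermediate
29 | 5,7,2',5'-tetrahydroxy-3,4'-dimethoxyflavone 5'-acetate | COc1cc(O)c(-c2oc3cc(O)cc(O)c3c(=O)c2OC)cc1OC(C)=O | target

**Totals**
Total step count: 15.
Longest linear sequence: 12 steps, from vanillin (steps 1–5, 8–10, 12–15).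

**Steps most likely to fail**

Step 12. Several processes could defeat the benzannulation:
- Photoreaction of the aryl-pyranone chromophore, or oligomerisation of the electron-poor ketene, may outrun capture by the ynol ether.
- The benzyl ynol ether may decay by sigmatropic rearrangement before it is consumed.
- The sequence may stall before the 6π closure.

The fallback uses known chemistry and reverses the logic: ring C is built onto a ready-made ring A by an Allan–Robinson flavone synthesis. It sets out from bromide 6. Bromine–lithium exchange (n-BuLi, THF, −78 °C) and CO2 give 2-(benzyloxy)-4-methoxy-5-(methoxymethoxy)benzoic acid F1. Half an equivalent of DCC dehydrates this to 2-(benzyloxy)-4-methoxy-5-(methoxymethoxy)benzoic anhydride F2. F2 is heated with commercial 2-methoxy-1-(2,4,6-trihydroxyphenyl)ethanone and Et3N at about 160 °C. Brief treatment of the crude condensate with KOH in aqueous EtOH frees any aroylated phenol and gives 2-Ar-5,7-dihydroxy-3-methoxy-4H-chromen-4-one F3. Alkylation of the more acidic, non-chelated 7-OH with one equivalent of BnBr (K2CO3, acetone) comes back to the route at 26.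

Step 10. Dipolar cycloaddition of diazomethane across the doubly activated ring double bond, or attack at the carbonate carbonyl of the anhydride, may compete with C-acylation.

The fallback avoids diazomethane and installs the diazo group by diazo transfer. It sets out from acid 14. Coupling with MeNHOMe·HCl (EDC·HCl, iPr2NEt, CH2Cl2) gives 6-Ar-N,5-dimethoxy-N-methyl-4-oxo-4H-pyran-2-carboxamide F4. MeMgBr (THF, −78 °C) converts it into 6-acetyl-2-Ar-3-methoxy-4H-pyran-4-one F5. LiN(SiMe3)2 followed by CF3CO2CH2CF3 gives 1-(6-Ar-5-methoxy-4-oxo-4H-pyran-2-yl)-4,4,4-trifluorobutane-1,3-dione F6. F6 is treated crude with MsN3, Et3N and H2O in MeCN (detrifluoroacetylative diazo transfer) and comes back to the route at 16.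

Step 8. Protodeboronation of the electron-rich ortho-alkoxy boronate, together with base-induced opening or hydrolytic debromination of the bromopyranone, may outrun a hindered transmetalation.

The fallback removes base and free OH from the coupling. It sets out from 11 and from aryllithium 7 (made from 6). Oxidation of 11 with CrO3/H2SO4 in acetone gives 6-bromo-5-methoxy-4-oxo-4H-pyran-2-carboxylic acid F7. MeOH with catalytic H2SO4 gives methyl 6-bromo-5-methoxy-4-oxo-4H-pyran-2-carboxylate F8. ZnCl2 converts 7 into [2-(benzyloxy)-4-methoxy-5-(methoxymethoxy)phenyl]zinc chloride F9. Negishi coupling of F8 with F9 (Pd(PPh3)4, THF, 50 °C) gives methyl 6-Ar-5-methoxy-4-oxo-4H-pyran-2-carboxylate F10. LiOH (THF/H2O, 0 °C) followed by citric acid comes back to the route at 14, so step 9 is bypassed as well.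

**Further compounds**
F1 | step 12 | 2-(benzyloxy)-4-methoxy-5-(methoxymethoxy)benzoic acid | COCOc1cc(C(=O)O)c(OCc2ccccc2)cc1OC
F2 | step 12 | 2-(benzyloxy)-4-methoxy-5-(methoxymethoxy)benzoic anhydride | COCOc1cc(C(=O)OC(=O)c2cc(OCOC)c(OC)cc2OCc2ccccc2)c(OCc2ccccc2)cc1OC
F3 | step 12 | 2-[2-(benzyloxy)-4-methoxy-5-(methoxymethoxy)phenyl]-5,7-dihydroxy-3-methoxy-4H-chromen-4-one | COc1c(-c2cc(OCOC)c(OC)cc2OCc2ccccc2)oc2cc(O)cc(O)c2c1=O
F4 | step 10 | 6-[2-(benzyloxy)-4-methoxy-5-(methoxymethoxy)phenyl]-N,5-dimethoxy-N-methyl-4-oxo-4H-pyran-2-carboxamide | CON(C)C(=O)c1cc(=O)c(OC)c(-c2cc(OCOC)c(OC)cc2OCc2ccccc2)o1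
F5 | step 10 | 6-acetyl-2-[2-(benzyloxy)-4-methoxy-5-(methoxymethoxy)phenyl]-3-methoxy-4H-pyran-4-one | CC(=O)c1cc(=O)c(OC)c(-c2cc(OCOC)c(OC)cc2OCc2ccccc2)o1
F6 | step 10 | 1-{6-[2-(benzyloxy)-4-methoxy-5-(methoxymethoxy)phenyl]-5-methoxy-4-oxo-4H-pyran-2-yl}-4,4,4-trifluorobutane-1,3-dione | O=C(CC(=O)C(F)(F)F)c1cc(=O)c(OC)c(-c2cc(OCOC)c(OC)cc2OCc2ccccc2)o1
F7 | step 8 | 6-bromo-5-methoxy-4-oxo-4H-pyran-2-carboxylic acid | OC(=O)c1cc(=O)c(OC)c(Br)o1
F8 | step 8 | methyl 6-bromo-5-methoxy-4-oxo-4H-pyran-2-carboxylate | COC(=O)c1cc(=O)c(OC)c(Br)o1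
F9 | step 8 | [2-(benzyloxy)-4-methoxy-5-(methoxymethoxy)phenyl]zinc chloride | Cl[Zn]c1cc(OCOC)c(OC)cc1OCc1ccccc1
F10 | step 8 | methyl 6-[2-(benzyloxy)-4-methoxy-5-(methoxymethoxy)phenyl]-5-methoxy-4-oxo-4H-pyran-2-carboxylate | COC(=O)c1cc(=O)c(OC)c(-c2cc(OCOC)c(OC)cc2OCc2ccccc2)o1
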